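**Retrosynthetic overview**

1. Target ⇒ bis-MOM alcohol 10 + angelic acid; the ester is put on before the phenols are unmasked, then the MOM groups leave under mild acid.
2. 10 ⇒ racemic, epimerisable 4-aryl-piperidin-3-one 9 by one Noyori dynamic-kinetic asymmetric hydrogenation that sets both stereocentres (cis, 3S,4R) at once.
3. 9 ⇒ N-methyl-3-hydroxypyridinium salt 7 by iridium-catalysed dearomatising partial hydrogenation: the piperidine is never built, it is a reduced pyridine.
4. 7 ⇒ 4-iodopyridin-3-ol + chromone 8-boronate (Suzuki union), the boronate coming from noreugenin by MOM protection, C8 bromination and borylation.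
5. Ring order: chromone (rings A and C) bought intact → pyridine attached at C8 → pyridine reduced to the piperidine last.

Assumption: the alkene in the SMILES is read as Z (angelate, not tiglate) and the piperidine as (3S,4R); noreugenin, 4-iodopyridin-3-ol, angelic acid and 2,4,6-trichlorobenzoyl chloride are taken as catalogue chemicals.

**Route**

Step 1
Reactants: 1 noreugenin (5,7-dihydroxy-2-methyl-4H-chromen-4-one)
Product: 2 5,7-bis(methoxymethoxy)-2-methyl-4H-chromen-4-one
Conditions: NaH (2.4 equiv), MOMCl (2.4 equiv), DMF, 0 °C → rt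
Reagents that add atoms: chloromethyl methyl ether (MOMCl), COCCl
Why: Williamson-type O-alkylation of both phenoxides, where NaH/DMF is strong enough to alkylate the hydrogen-bonded 5-OH, and MOM is chosen because it survives base, Pd, H2 and alkoxide yet leaves under acid mild enough for an angelate.

Step 2
Reactants: 2 5,7-bis(methoxymethoxy)-2-methyl-4H-chromen-4-one
Product: 3 8-bromo-5,7-bis(methoxymethoxy)-2-methyl-4H-chromen-4-one
Conditions: NBS (1.05 equiv), DMF, 0 °C → rt, dark
Reagents that add atoms: N-bromosuccinimide, O=C1CCC(=O)N1Br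
Why: Electrophilic aromatic bromination, which in 5,7-dialkoxychromones goes to C8 because C6 is buttressed by two OMOM groups, while neutral NBS/DMF spares the acetals and the 2-methyl group.

Step 3
Reactants: 3 8-bromo-5,7-bis(methoxymethoxy)-2-methyl-4H-chromen-4-one
Product: 4 5,7-bis(methoxymethoxy)-2-methyl-8-(4,4,5,5-tetramethyl-1,3,2-dioxaborolan-2-yl)-4H-chromen-4-one
Conditions: B2pin2 (1.5 equiv), PdCl2(dppf) (5 mol %), KOAc (3 equiv), 1,4-dioxane, 90 °C
Reagents that add atoms: bis(pinacolato)diboron, CC1(C)OB(OC1(C)C)B1OC(C)(C)C(C)(C)O1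
Why: Miyaura borylation of an electron-rich aryl bromide under weak acetate base, conditions that chromone 8-halides tolerate and that give a pinacol ester robust enough to isolate.

Step 4
Reactants: 4 5,7-bis(methoxymethoxy)-2-methyl-8-(4,4,5,5-tetramethyl-1,3,2-dioxaborolan-2-yl)-4H-chromen-4-one; 5 4-iodopyridin-3-ol
Product: 6 8-(3-hydroxypyridin-4-yl)-5,7-bis(methoxymethoxy)-2-methyl-4H-chromen-4-one
Conditions: Pd(OAc)2 (5 mol %), SPhos (10 mol %), K3PO4 (3 equiv), dioxane/H2O (5:1), 80 °C
Reagents that add atoms: none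
Why: Suzuki–Miyaura coupling in which the bulky biarylphosphine drives formation of the tri-ortho-substituted biaryl faster than protodeboronation, and the unprotected pyridinol is carried as its phenoxide so no extra protecting group is needed.

Step 5
Reactants: 6 8-(3-hydroxypyridin-4-yl)-5,7-bis(methoxymethoxy)-2-methyl-4H-chromen-4-one
Product: 7 4-[5,7-bis(methoxymethoxy)-2-methyl-4-oxo-4H-chromen-8-yl]-3-hydroxy-1-methylpyridin-1-ium iodide
Conditions: MeI (3 equiv), MeCN, 45 °C, sealed tube
Reagents that add atoms: iodomethane, CI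
Why: Menshutkin N-alkylation, since neutral 3-hydroxypyridines alkylate on nitrogen and the chromone carbonyl and MOM acetals are inert to MeI, which installs the N-methyl of the target and activates the ring for reduction.

Step 6
Reactants: 7 4-[5,7-bis(methoxymethoxy)-2-methyl-4-oxo-4H-chromen-8-yl]-3-hydroxy-1-methylpyridin-1-ium iodide
Product: 9 rac-8-(1-methyl-3-oxopiperidin-4-yl)-5,7-bis(methoxymethoxy)-2-methyl-4H-chromen-4-one, via tetrahydropyridin-3-ol enol 8 (not isolated)
Conditions: [Ir(cod)Cl]2 (2 mol %), PPh3 (8 mol %), NaHCO3 (1.1 equiv), H2 (40 bar), ClCH2CH2Cl, 50 °C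
Reagents that add atoms: none
Why: Iridium-catalysed selective partial hydrogenation of a 3-hydroxypyridinium salt, in which two equivalents of H2 give the 1,2,5,6-tetrahydropyridin-3-ol that ketonises and so escapes further reduction, the Ir/PPh3 hydride leaving ketones and the vinylogous-ester chromone untouched, while C4 is formed racemic and stays epimerisable.

Step 7
Reactants: 9 rac-8-(1-methyl-3-oxopiperidin-4-yl)-5,7-bis(methoxymethoxy)-2-methyl-4H-chromen-4-one
Product: 10 8-[(3S,4R)-3-hydroxy-1-methylpiperidin-4-yl]-5,7-bis(methoxymethoxy)-2-methyl-4H-chromen-4-one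
Conditions: RuCl2[(S)-binap][(R,R)-dpen] (1 mol %), KOtBu (10 mol %), H2 (20 bar), i-PrOH/THF (3:1), 25 °C
Reagents that add atoms: none
Why: Noyori asymmetric hydrogenation with dynamic kinetic resolution, in which the alkoxide racemises the α-aryl centre through the enolate faster than reduction, the catalyst consumes the (4R)-ketone, and equatorial hydride delivery gives the axial 3-OH cis to the equatorial aryl group, setting C3 (S) and C4 (R) together, the catalyst hand being chosen by analogy with the (1R,2R)-cis alcohols obtained from 2-substituted cyclohexanones.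

Step 8
Reactants: 10 8-[(3S,4R)-3-hydroxy-1-methylpiperidin-4-yl]-5,7-bis(methoxymethoxy)-2-methyl-4H-chromen-4-one; 11 angelic acid [(2Z)-2-methylbut-2-enoic acid]; 12 2,4,6-trichlorobenzoyl chloride
Product: 14 (3S,4R)-4-[5,7-bis(methoxymethoxy)-2-methyl-4-oxo-4H-chromen-8-yl]-1-methylpiperidin-3-yl (2Z)-2-methylbut-2-enoate, via mixed Yamaguchi anhydride 13 (not isolated)
Conditions: 11, 12, Et3N (1.0 equiv each), toluene, rt, 2 h; then 10, toluene, 70 °C, no DMAP
Reagents that add atoms: none
Why: Yamaguchi esterification run without a nucleophilic catalyst or excess amine, so the hindered axial alcohol attacks the unhindered angeloyl carbonyl of the mixed anhydride while the addition–elimination pathway that isomerises angelate to tiglate is shut off, and no stereocentre is touched.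

Step 9
Reactants: 14 (3S,4R)-4-[5,7-bis(methoxymethoxy)-2-methyl-4-oxo-4H-chromen-8-yl]-1-methylpiperidin-3-yl (2Z)-2-methylbut-2-enoate
Product: 15 (3S,4R)-4-(5,7-dihydroxy-2-methyl-4-oxo-4H-chromen-8-yl)-1-methylpiperidin-3-yl (2Z)-2-methylbut-2-enoate (target)
Conditions: 3 M aq. HCl/THF (1:2), rt → 40 °C; then aq. NaHCO3 to pH 8
Reagents that add atoms: none
Why: Acid-catalysed hydrolysis of the two aryl methoxymethyl acetals, which is much faster than hydrolysis of the hindered conjugated ester on the protonated amine and too mild for Z/E isomerisation or 8-to-6 chromone rearrangement.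

**Compound list**

1 | noreugenin (5,7-dihydroxy-2-methyl-4H-chromen-4-one) | Cc1cc(=O)c2c(O)cc(O)cc2o1 | starting material
2 | 5,7-bis(methoxymethoxy)-2-methyl-4H-chromen-4-one | Cc1cc(=O)c2c(OCOC)cc(OCOC)cc2o1 | intermediate
3 | 8-bromo-5,7-bis(methoxymethoxy)-2-methyl-4H-chromen-4-one | Cc1cc(=O)c2c(OCOC)cc(OCOC)c(Br)c2o1 | intermediate
4 | 5,7-bis(methoxymethoxy)-2-methyl-8-(4,4,5,5-tetramethyl-1,3,2-dioxaborolan-2-yl)-4H-chromen-4-one | Cc1cc(=O)c2c(OCOC)cc(OCOC)c(B3OC(C)(C)C(C)(C)O3)c2o1 | intermediate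
5 | 4-iodopyridin-3-ol | Oc1cnccc1I | starting material
6 | 8-(3-hydroxypyridin-4-yl)-5,7-bis(methoxymethoxy)-2-methyl-4H-chromen-4-one | Cc1cc(=O)c2c(OCOC)cc(OCOC)c(-c3ccncc3O)c2o1 | intermediate
7 | 4-[5,7-bis(methoxymethoxy)-2-methyl-4-oxo-4H-chromen-8-yl]-3-hydroxy-1-methylpyridin-1-ium iodide | Cc1cc(=O)c2c(OCOC)cc(OCOC)c(-c3cc[n+](C)cc3O)c2o1.[I-] | intermediate
8 | 8-(3-hydroxy-1-methyl-1,2,5,6-tetrahydropyridin-4-yl)-5,7-bis(methoxymethoxy)-2-methyl-4H-chromen-4-one (enol, not isolated) | Cc1cc(=O)c2c(OCOC)cc(OCOC)c(C3=C(O)CN(C)CC3)c2o1 | intermediate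
9 | rac-8-(1-methyl-3-oxopiperidin-4-yl)-5,7-bis(methoxymethoxy)-2-methyl-4H-chromen-4-one | Cc1cc(=O)c2c(OCOC)cc(OCOC)c(C3CCN(C)CC3=O)c2o1 | intermediate
10 | 8-[(3S,4R)-3-hydroxy-1-methylpiperidin-4-yl]-5,7-bis(methoxymethoxy)-2-methyl-4H-chromen-4-one | O[C@@H]1CN(C)CC[C@@H]1c1c(OCOC)cc(OCOC)c2c(=O)cc(C)oc12 | intermediate
11 | angelic acid [(2Z)-2-methylbut-2-enoic acid] | C/C=C(/C)C(=O)O | starting material
12 | 2,4,6-trichlorobenzoyl chloride | O=C(Cl)c1c(Cl)cc(Cl)cc1Cl | starting material
13 | (2Z)-2-methylbut-2-enoic 2,4,6-trichlorobenzoic anhydride (not isolated) | C/C=C(/C)C(=O)OC(=O)c1c(Cl)cc(Cl)cc1Cl | intermediate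
14 | (3S,4R)-4-[5,7-bis(methoxymethoxy)-2-methyl-4-oxo-4H-chromen-8-yl]-1-methylpiperidin-3-yl (2Z)-2-methylbut-2-enoate | C/C=C(/C)C(=O)O[C@@H]1CN(C)CC[C@@H]1c1c(OCOC)cc(OCOC)c2c(=O)cc(C)oc12 | intermediate
15 | (3S,4R)-4-(5,7-dihydroxy-2-methyl-4-oxo-4H-chromen-8-yl)-1-methylpiperidin-3-yl (2Z)-2-methylbut-2-enoate | C/C=C(/C)C(=O)O[C@@H]1CN(C)CC[C@@H]1c1c(O)cc(O)c2c(=O)cc(C)oc12 | target

**Step count and risks**

Total step count: 9. Longest linear sequence: 9 steps (1 → 15).

The three steps most likely to fail: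

Step 7, the dynamic-kinetic asymmetric hydrogenation. The di-ortho-substituted aryl group may slow the catalyst or erode the ee, and the sense of induction rests on analogy; it must be confirmed on the first run, and if it is reversed the mirror-image catalyst is used. The fallback replaces catalyst control by substrate control plus resolution; it sets out from 9 and comes back at 10. Reduction of 9 with LiBH(s-Bu)3 (THF, −78 °C) attacks equatorially and gives the racemic cis-alcohol rac-8-[(3S,4R)-3-hydroxy-1-methylpiperidin-4-yl]-5,7-bis(methoxymethoxy)-2-methyl-4H-chromen-4-one F5. Preparative chiral SFC on an amylose phase then separates 10 from its mirror image 8-[(3R,4S)-3-hydroxy-1-methylpiperidin-4-yl]-5,7-bis(methoxymethoxy)-2-methyl-4H-chromen-4-one F6, which is discarded.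

Step 6, the partial hydrogenation of the pyridinium salt. It could stall on the hindered, iodide-containing substrate or over-reduce. The fallback replaces selective hydrogenation by exhaustive hydride reduction and re-oxidation; it sets out from 7 and comes back at 9. NaBH4 (MeOH, 0 °C) reduces the pyridinium ring far faster than the electron-rich chromone and gives 8-(3-hydroxy-1-methylpiperidin-4-yl)-5,7-bis(methoxymethoxy)-2-methyl-4H-chromen-4-one F4 as a mixture of racemic cis and trans isomers, whose stereochemistry does not matter. Swern oxidation ((COCl)2, DMSO, Et3N, CH2Cl2, −78 °C) then gives 9.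

Step 4, the Suzuki union. The 2,6-dioxygenated aryl boronate may protodeboronate, and the free pyridinolate may slow the catalyst. The fallback reverses the polarity of the coupling and skips boronate 4; it sets out from bromide 3 and iodopyridinol 5 and comes back at 6. O-Benzylation of 5 (BnBr, K2CO3, DMF) gives 3-(benzyloxy)-4-iodopyridine F1. Zinc insertion (Zn dust, LiCl, THF, 40 °C) gives [3-(benzyloxy)pyridin-4-yl]zinc iodide F2. Negishi coupling of F2 with 3 (Pd(OAc)2, SPhos, THF, 60 °C) gives 8-[3-(benzyloxy)pyridin-4-yl]-5,7-bis(methoxymethoxy)-2-methyl-4H-chromen-4-one F3. Hydrogenolysis (H2 1 atm, 10% Pd/C, EtOAc/MeOH, rt, stopped after one equivalent) returns 6.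

**Further compounds**

F1 | step 4 | 3-(benzyloxy)-4-iodopyridine | Ic1ccncc1OCc1ccccc1
F2 | step 4 | [3-(benzyloxy)pyridin-4-yl]zinc iodide | I[Zn]c1ccncc1OCc1ccccc1
F3 | step 4 | 8-[3-(benzyloxy)pyridin-4-yl]-5,7-bis(methoxymethoxy)-2-methyl-4H-chromen-4-one | Cc1cc(=O)c2c(OCOC)cc(OCOC)c(-c3ccncc3OCc3ccccc3)c2o1
F4 | step 6 | 8-(3-hydroxy-1-methylpiperidin-4-yl)-5,7-bis(methoxymethoxy)-2-methyl-4H-chromen-4-one (cis/trans mixture, racemic) | Cc1cc(=O)c2c(OCOC)cc(OCOC)c(C3CCN(C)CC3O)c2o1
F5 | step 7 | rac-cis-8-(3-hydroxy-1-methylpiperidin-4-yl)-5,7-bis(methoxymethoxy)-2-methyl-4H-chromen-4-one (1:1 mixture of 10 and F6) | O[C@@H]1CN(C)CC[C@@H]1c1c(OCOC)cc(OCOC)c2c(=O)cc(C)oc12.O[C@H]1CN(C)CC[C@H]1c1c(OCOC)cc(OCOC)c2c(=O)cc(C)oc12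
F6 | step 7 | 8-[(3R,4S)-3-hydroxy-1-methylpiperidin-4-yl]-5,7-bis(methoxymethoxy)-2-methyl-4H-chromen-4-one | O[C@H]1CN(C)CC[C@H]1c1c(OCOC)cc(OCOC)c2c(=O)cc(C)oc12
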